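Numbering of the target: C1 and C4 carry the benzoates, C2=C3 is the alkene, C5 carries OH, C6 carries OH and CH2OH. Enabling feature: C6 is a tertiary carbinol next to carbinol C5, so at the C5-ketone level C5/C6 is an alpha-ketol. The cis C1/C4 benzoates are related by a local mirror plane through the C2=C3 and C5–C6 bonds.
Retrosynthesis: C5–H is cut first (ketone reduction). The C1–C6 bond is then cut and C1 rejoined to C5, which contracts the cyclohexene to a meso 2-acylcyclopent-4-ene-1,2,3-triol. Next come the C5–C6 bond (acyl anion plus meso ketone), C5=O (from an isopropylidene group), and C1–O and C4–O (both from one O2).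
Forward: the five-membered ring of 6,6-dimethylfulvene takes up O2 across its diene and the exocyclic alkene is cleaved to a ketone. A two-carbon hydroxyacetyl unit is added, and the cyclopentene is enlarged to the cyclohexene by a 1,2-shift.
Stereochemistry: C1/C4 are cis from suprafacial O2 addition, and the tertiary carbinol comes from addition anti to both silyloxy groups. The absolute configuration and C6 come from a chiral copper chelate that selects one of two enantiotopic ring carbons in the shift. C5 comes from hydride delivery directed by the C6 hydroxyl group.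

Key step: step 9

Assumption: one enantiomer of the ligand is taken to favour migration of the (S)-configured ring carbon of the meso ketol; that enantiomer is chosen by trial.

Step 1
Reactants: 1 6,6-dimethylfulvene
Product: 3 meso-(1R,4S)-5-(propan-2-ylidene)cyclopent-2-ene-1,4-diol (cis-diol), via fulvene endoperoxide 2 (not isolated)
Conditions: O2, visible light, rose bengal (cat.), thiourea, MeOH, −30 °C to rt
Reagents that add atoms: dioxygen O=O
Why: Singlet-oxygen [4+2] cycloaddition to the ring diene of a fulvene followed by in situ thiourea reduction of the O–O bond is a known reaction type for cyclopentadienes and fulvenes, and since both oxygen atoms are delivered suprafacially by one O2 molecule the two new carbinol centres are necessarily cis, which makes the diol meso.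

Step 2
Reactants: 3 meso-(1R,4S)-5-(propan-2-ylidene)cyclopent-2-ene-1,4-diol
Product: 4 meso-(1R,4S)-1,4-bis(tert-butyldimethylsilyloxy)-5-(propan-2-ylidene)cyclopent-2-ene
Conditions: TBSCl, imidazole, DMF, rt
Reagents that add atoms: tert-butyldimethylsilyl chloride CC(C)(C)[Si](C)(C)Cl
Why: Imidazole-promoted silyl ether formation masks both allylic alcohols against ozone and the organometallic reagent and touches no stereocentre.

Step 3
Reactants: 4 meso-(1R,4S)-1,4-bis(tert-butyldimethylsilyloxy)-5-(propan-2-ylidene)cyclopent-2-ene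
Product: 5 meso-(2R,5S)-2,5-bis(tert-butyldimethylsilyloxy)cyclopent-3-en-1-one
Conditions: O3 (dosed to a Sudan Red 7B end point), CH2Cl2, −78 °C; then Me2S, −78 °C to rt
Reagents that add atoms: ozone [O-][O+]=O
Why: Ozonolysis with reductive work-up should be chemoselective because the tetrasubstituted exocyclic alkene is much more electron-rich than the disubstituted ring alkene, so that ozone dosed to a dye end point cleaves only the isopropylidene group and leaves both stereocentres untouched.

Step 4
Reactants: 5 meso-(2R,5S)-2,5-bis(tert-butyldimethylsilyloxy)cyclopent-3-en-1-one; 6 ethyl vinyl ether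
Product: 9 meso-(2R,5S)-2,5-bis(tert-butyldimethylsilyloxy)-1-(1-ethoxyvinyl)cyclopent-3-en-1-ol (OH cis to both silyloxy groups), via 1-ethoxyvinyllithium 7 (not isolated), via (1-ethoxyvinyl)cerium dichloride 8 (not isolated)
Conditions: 6, t-BuLi, THF, −78 to 0 °C; CeCl3, THF, −78 °C; then 5, −78 °C; aq NH4Cl
Reagents that add atoms: none
Why: 1,2-Addition of an acyl anion equivalent (alpha-metallated enol ether) in its weakly basic organocerium form, which suppresses enolisation of the doubly activated ketone, should occur on the face opposite to the two cis silyloxy groups, so that the new tertiary hydroxyl group ends cis to both of them.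

Step 5
Reactants: 9 meso-(2R,5S)-2,5-bis(tert-butyldimethylsilyloxy)-1-(1-ethoxyvinyl)cyclopent-3-en-1-ol
Product: 10 meso-(1R,3S)-2-(1-ethoxyvinyl)cyclopent-4-ene-1,2,3-triol (all three OH cis)
Conditions: TBAF, THF, 0 °C to rt
Reagents that add atoms: none
Why: Fluoride-induced silyl ether cleavage is non-acidic, so the two secondary alcohols are freed while the acid-labile enol ether and the stereocentres are preserved.

Step 6
Reactants: 10 meso-(1R,3S)-2-(1-ethoxyvinyl)cyclopent-4-ene-1,2,3-triol
Product: 11 meso-(1R,3S)-2-(1-ethoxyvinyl)-2-hydroxycyclopent-4-ene-1,3-diyl dibenzoate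
Conditions: BzCl, Et3N, DMAP (cat.), CH2Cl2, 0 °C
Reagents that add atoms: benzoyl chloride O=C(Cl)c1ccccc1
Why: DMAP-catalysed acylation esterifies the two secondary allylic alcohols and leaves the hindered tertiary alcohol free, and the basic medium spares the enol ether.

Step 7
Reactants: 11 meso-(1R,3S)-2-(1-ethoxyvinyl)-2-hydroxycyclopent-4-ene-1,3-diyl dibenzoate
Product: 13 meso-(1R,3S)-2-hydroxy-2-(hydroxyacetyl)cyclopent-4-ene-1,3-diyl dibenzoate, via ethyl hemiketal 12 (not isolated)
Conditions: OsO4 (cat.), NMO, acetone/H2O, 0 °C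
Reagents that add atoms: N-methylmorpholine N-oxide C[N+]1([O-])CCOCC1; water O
Why: Catalytic OsO4 dihydroxylation of an enol ether is a known route to alpha-hydroxy ketones, and here the electron-rich enol ether should react far faster than the ring alkene that two allylic benzoates deactivate, after which the hemiketal loses ethanol to leave the hydroxyacetyl group.

Step 8
Reactants: 13 meso-(1R,3S)-2-hydroxy-2-(hydroxyacetyl)cyclopent-4-ene-1,3-diyl dibenzoate
Product: 14 meso-(1R,3S)-2-[(tert-butyldiphenylsilyloxy)acetyl]-2-hydroxycyclopent-4-ene-1,3-diyl dibenzoate (OH cis to both benzoates, acyl group on the other face)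
Conditions: TBDPSCl, imidazole, CH2Cl2, 0 °C
Reagents that add atoms: tert-butyldiphenylsilyl chloride CC(C)(C)[Si](Cl)(c1ccccc1)c1ccccc1
Why: Silylation with a bulky chlorosilane is selective for the primary alcohol, and the weakly Lewis basic silyl ether blocks aldose-ketose isomerisation and retro-aldol loss of formaldehyde in the next steps.

Step 9
Reactants: 14 meso-(1R,3S)-2-[(tert-butyldiphenylsilyloxy)acetyl]-2-hydroxycyclopent-4-ene-1,3-diyl dibenzoate
Product: 15 (1S,4R,6S)-6-[(tert-butyldiphenylsilyloxy)methyl]-6-hydroxy-5-oxocyclohex-2-ene-1,4-diyl dibenzoate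
Conditions: Cu(OTf)2 (cat.), t-Bu-box [2,2'-(propane-2,2-diyl)bis(4-tert-butyl-4,5-dihydrooxazole)] (cat.; the antipode that gives 15), 4 Å molecular sieves, ClCH2CH2Cl, 40 °C
Reagents that add atoms: none
Why: Proposed new method: Cu(OTf)2 and the bisoxazoline give a divalent copper Lewis acid that binds the tertiary OH and the ketone oxygen of 14 as a five-membered chelate, and in this cisoid array one ring bond of the carbinol carbon (C2–C3) shifts with its electron pair to the activated carbonyl carbon while C2 becomes the new ketone, which is an alpha-ketol (acyloin) rearrangement driven by loss of the strain and eclipsing of the crowded cyclopentene. The closest known reaction types are the Lewis acid induced enlargement of 1-acylcyclopentanols to 2-hydroxycyclohexanones, the D-homoannulation of 17-hydroxy-20-oxo steroids that carry a 21-oxygenated side chain, and enantioselective alpha-ketol shifts of simple achiral ketols under chiral nickel or copper Lewis acids, whereas the choice between the two enantiotopic, allylic, benzoyloxy-bearing carbons of a meso ketol has not been shown. The six-membered ring is not formed by an exo or endo cyclisation but by a suprafacial 1,2-carbon shift that inserts the former side-chain carbonyl carbon between C2 and C3 of the five-membered ring with retention at the migrating carbon, so that the old C3, C4, C5, C1 and C2 become C1, C2, C3, C4 and C5 and the inserted carbon becomes C6. The one new stereocentre C6 is fixed by the chelate, because the carbonyl oxygen is held on the side of the old hydroxyl group and the side chain hangs from the face opposite to the benzoates, so the new OH ends cis to the C1 benzoate and the silyloxymethyl group trans to it. The step needs enantiotopic-group selection, which the twofold-symmetric ligand should provide by twisting the chelate so that only the C2–C3 bond lies parallel to the carbonyl pi* orbital, while in the substrate the mirror plane removes any regiochemical alternative, the bulky and weakly basic silyl ether leaves the ketol as the only bidentate site, and the fully substituted C6 blocks enolisation on that side. Mild temperature and short contact are needed so that the slower degenerate shift of the silyloxymethyl group in 15, which would racemise it, and enolisation at C4 do not set in.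

Step 10
Reactants: 15 (1S,4R,6S)-6-[(tert-butyldiphenylsilyloxy)methyl]-6-hydroxy-5-oxocyclohex-2-ene-1,4-diyl dibenzoate
Product: 16 (1S,4R,5S,6R)-6-[(tert-butyldiphenylsilyloxy)methyl]-5,6-dihydroxycyclohex-2-ene-1,4-diyl dibenzoate
Conditions: Me4NBH(OAc)3, MeCN/AcOH, −30 °C
Reagents that add atoms: none
Why: In this hydroxyl-directed ketone reduction with a triacetoxyborohydride (Saksena–Evans reduction, here through the neighbouring tertiary C6 hydroxyl group) boron is bound on the face of the benzoates and hands its hydride to that face of C5=O, an approach that the bulky silyloxymethyl group on the other face also favours, so the C5–OH should form trans to the C6–OH and to the C4 benzoate, and the acidic medium avoids enolisation at C4.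

Step 11
Reactants: 16 (1S,4R,5S,6R)-6-[(tert-butyldiphenylsilyloxy)methyl]-5,6-dihydroxycyclohex-2-ene-1,4-diyl dibenzoate
Product: 17 (1S,4R,5S,6R)-5,6-dihydroxy-6-(hydroxymethyl)cyclohex-2-ene-1,4-diyl dibenzoate (target)
Conditions: HF·pyridine, pyridine/THF, 0 °C to rt
Reagents that add atoms: none
Why: Fluoride cleavage of the silyl ether under buffered, mildly acidic conditions frees the primary alcohol without the base-induced benzoyl migration that a basic fluoride source could cause.

Compound list
1 | 6,6-dimethylfulvene | CC(C)=C1C=CC=C1 | starting material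
2 | (1R,4S)-7-(propan-2-ylidene)-2,3-dioxabicyclo[2.2.1]hept-5-ene (fulvene endoperoxide) | O1[C@H]2C=C[C@@H](O1)C2=C(C)C | intermediate
3 | meso-(1R,4S)-5-(propan-2-ylidene)cyclopent-2-ene-1,4-diol | O[C@H]1C=C[C@@H](O)C1=C(C)C | intermediate
4 | meso-(1R,4S)-1,4-bis(tert-butyldimethylsilyloxy)-5-(propan-2-ylidene)cyclopent-2-ene | CC(C)(C)[Si](C)(C)O[C@H]1C=C[C@@H](O[Si](C)(C)C(C)(C)C)C1=C(C)C | intermediate
5 | meso-(2R,5S)-2,5-bis(tert-butyldimethylsilyloxy)cyclopent-3-en-1-one | CC(C)(C)[Si](C)(C)O[C@H]1C=C[C@@H](O[Si](C)(C)C(C)(C)C)C1=O | intermediate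
6 | ethyl vinyl ether | C=COCC | starting material
7 | 1-ethoxyvinyllithium | [Li]C(=C)OCC | intermediate
8 | (1-ethoxyvinyl)cerium dichloride | C=C(OCC)[Ce](Cl)Cl | intermediate
9 | meso-(2R,5S)-2,5-bis(tert-butyldimethylsilyloxy)-1-(1-ethoxyvinyl)cyclopent-3-en-1-ol (OH cis to both silyloxy groups) | CC(C)(C)[Si](C)(C)O[C@H]1C=C[C@@H](O[Si](C)(C)C(C)(C)C)[C@]1(O)C(=C)OCC | intermediate
10 | meso-(1R,3S)-2-(1-ethoxyvinyl)cyclopent-4-ene-1,2,3-triol (all OH cis) | O[C@H]1C=C[C@@H](O)[C@]1(O)C(=C)OCC | intermediate
11 | meso-(1R,3S)-2-(1-ethoxyvinyl)-2-hydroxycyclopent-4-ene-1,3-diyl dibenzoate | O=C(O[C@H]1C=C[C@@H](OC(=O)c2ccccc2)[C@]1(O)C(=C)OCC)c1ccccc1 | intermediate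
12 | ethyl hemiketal, 2-(1-ethoxy-1,2-dihydroxyethyl)-2-hydroxycyclopent-4-ene-1,3-diyl dibenzoate (both configurations at the hemiketal carbon) | O=C(O[C@H]1C=C[C@@H](OC(=O)c2ccccc2)[C@]1(O)C(O)(CO)OCC)c1ccccc1 | intermediate
13 | meso-(1R,3S)-2-hydroxy-2-(hydroxyacetyl)cyclopent-4-ene-1,3-diyl dibenzoate | O=C(O[C@H]1C=C[C@@H](OC(=O)c2ccccc2)[C@]1(O)C(=O)CO)c1ccccc1 | intermediate
14 | meso-(1R,3S)-2-[(tert-butyldiphenylsilyloxy)acetyl]-2-hydroxycyclopent-4-ene-1,3-diyl dibenzoate | O=C(O[C@H]1C=C[C@@H](OC(=O)c2ccccc2)[C@]1(O)C(=O)CO[Si](c2ccccc2)(c2ccccc2)C(C)(C)C)c1ccccc1 | intermediate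
15 | (1S,4R,6S)-6-[(tert-butyldiphenylsilyloxy)methyl]-6-hydroxy-5-oxocyclohex-2-ene-1,4-diyl dibenzoate | O=C(O[C@H]1C=C[C@@H](OC(=O)c2ccccc2)C(=O)[C@]1(O)CO[Si](c2ccccc2)(c2ccccc2)C(C)(C)C)c1ccccc1 | intermediate
16 | (1S,4R,5S,6R)-6-[(tert-butyldiphenylsilyloxy)methyl]-5,6-dihydroxycyclohex-2-ene-1,4-diyl dibenzoate | O=C(O[C@H]1C=C[C@@H](OC(=O)c2ccccc2)[C@H](O)[C@]1(O)CO[Si](c2ccccc2)(c2ccccc2)C(C)(C)C)c1ccccc1 | intermediate
17 | (1S,4R,5S,6R)-5,6-dihydroxy-6-(hydroxymethyl)cyclohex-2-ene-1,4-diyl dibenzoate | O=C(O[C@H]1C=C[C@@H](OC(=O)c2ccccc2)[C@H](O)[C@]1(O)CO)c1ccccc1 | target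

Total step count: 11. Longest linear sequence: 11 steps (from 1).

Steps most likely to fail

Step 9. Three things may go wrong:
- weak discrimination between the two enantiotopic ring carbons;
- sluggish migration of a carbon that bears an electron-withdrawing benzoate;
- loss of optical purity through the degenerate shift of the side chain.

The fallback sets out from 14 and comes back at 17. The shift is run with an achiral Lewis acid (Sc(OTf)3 cat., ClCH2CH2Cl), which is the known ring enlargement of 1-acylcyclopentanols. It should give 15 as a racemate together with its mirror image ent-15 F1. Steps 10 and 11 are applied to the racemate, which carries along ent-16 F2 and ent-17 F3. The racemic triol is then resolved by lipase-catalysed acetylation of the primary alcohol with vinyl acetate in t-BuOMe. This is a kinetic resolution, with the enzyme chosen by screening so that the unwanted antipode reacts faster. That antipode is removed as the primary acetate of ent-17 F4, and unreacted 17 is separated by chromatography.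

Step 4. Enolisation and double-bond migration of the doubly activated ketone may compete with addition of the hindered nucleophile. The fallback sets out from 5 and comes back at 14. It uses a much less basic, slim nucleophile and builds the ketone by oxidation-state adjustment:
- LiC≡CSiMe3 in THF at −78 °C should give the silylethynyl carbinol F5.
- TBAF removes all three silyl groups to give the ethynyl triol F6.
- BzCl, Et3N and DMAP give the ethynyl dibenzoate F7.
- Semihydrogenation (H2, Pd/CaCO3/Pb(OAc)2, quinoline) gives the vinyl carbinol F8.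
- OsO4 (cat.) and NMO dihydroxylate the vinyl group to the triol F9.
- TBDPSCl and imidazole protect the primary alcohol as the silyl ether F10.
- Dess–Martin oxidation of the remaining secondary alcohol gives 14.

Step 3. Ozone may also attack the ring alkene, so chemoselectivity may be incomplete. The fallback sets out from 4 and comes back at 5. The exocyclic alkene is first epoxidised with mCPBA (NaHCO3, CH2Cl2, 0 °C), an electrophilic oxidant with a stronger preference for the tetrasubstituted alkene, to give the spiro-epoxide F11. The epoxide is then cleaved with H5IO6 in Et2O/THF to 5.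

Further compounds
F1 | step 9 | ent-15, (1R,4S,6R)-6-[(tert-butyldiphenylsilyloxy)methyl]-6-hydroxy-5-oxocyclohex-2-ene-1,4-diyl dibenzoate | O=C(O[C@@H]1C=C[C@H](OC(=O)c2ccccc2)C(=O)[C@@]1(O)CO[Si](c2ccccc2)(c2ccccc2)C(C)(C)C)c1ccccc1
F2 | step 9 | ent-16, (1R,4S,5R,6S)-6-[(tert-butyldiphenylsilyloxy)methyl]-5,6-dihydroxycyclohex-2-ene-1,4-diyl dibenzoate | O=C(O[C@@H]1C=C[C@H](OC(=O)c2ccccc2)[C@@H](O)[C@@]1(O)CO[Si](c2ccccc2)(c2ccccc2)C(C)(C)C)c1ccccc1
F3 | step 9 | ent-17, (1R,4S,5R,6S)-5,6-dihydroxy-6-(hydroxymethyl)cyclohex-2-ene-1,4-diyl dibenzoate | O=C(O[C@@H]1C=C[C@H](OC(=O)c2ccccc2)[C@@H](O)[C@@]1(O)CO)c1ccccc1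
F4 | step 9 | primary acetate of ent-17 | O=C(O[C@@H]1C=C[C@H](OC(=O)c2ccccc2)[C@@H](O)[C@@]1(O)COC(C)=O)c1ccccc1
F5 | step 4 | meso-(2R,5S)-2,5-bis(tert-butyldimethylsilyloxy)-1-[(trimethylsilyl)ethynyl]cyclopent-3-en-1-ol (OH cis to both silyloxy groups) | CC(C)(C)[Si](C)(C)O[C@H]1C=C[C@@H](O[Si](C)(C)C(C)(C)C)[C@]1(O)C#C[Si](C)(C)C
F6 | step 4 | meso-(1R,3S)-2-ethynylcyclopent-4-ene-1,2,3-triol (all OH cis) | O[C@H]1C=C[C@@H](O)[C@]1(O)C#C
F7 | step 4 | meso-(1R,3S)-2-ethynyl-2-hydroxycyclopent-4-ene-1,3-diyl dibenzoate | O=C(O[C@H]1C=C[C@@H](OC(=O)c2ccccc2)[C@]1(O)C#C)c1ccccc1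
F8 | step 4 | meso-(1R,3S)-2-hydroxy-2-vinylcyclopent-4-ene-1,3-diyl dibenzoate | O=C(O[C@H]1C=C[C@@H](OC(=O)c2ccccc2)[C@]1(O)C=C)c1ccccc1
F9 | step 4 | 2-(1,2-dihydroxyethyl)-2-hydroxycyclopent-4-ene-1,3-diyl dibenzoate (both configurations at the side-chain carbinol) | O=C(O[C@H]1C=C[C@@H](OC(=O)c2ccccc2)[C@]1(O)C(O)CO)c1ccccc1
F10 | step 4 | 2-[2-(tert-butyldiphenylsilyloxy)-1-hydroxyethyl]-2-hydroxycyclopent-4-ene-1,3-diyl dibenzoate (both configurations at the side-chain carbinol) | O=C(O[C@H]1C=C[C@@H](OC(=O)c2ccccc2)[C@]1(O)C(O)CO[Si](c2ccccc2)(c2ccccc2)C(C)(C)C)c1ccccc1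
F11 | step 3 | meso spiro-epoxide, 4,7-bis(tert-butyldimethylsilyloxy)-2,2-dimethyl-1-oxaspiro[2.4]hept-5-ene (epoxide oxygen anti to the silyloxy groups) | CC(C)(C)[Si](C)(C)O[C@H]1C=C[C@@H](O[Si](C)(C)C(C)(C)C)[C@]12OC2(C)C
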